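**Assumption:** the target has no stereocentre, so there is no enantiomer to select; the tetralone-stage stereocentres are formed racemic and are erased when the quinone is made.

**Retrosynthetic overview**
1. Target 20 ← salvipisone 19 (O-acetylation) ← 3-isopropyl-1-tetralone 18 by base-mediated autoxidation, which installs C2–OH and C4=O.
2. 18 ← β-keto ester 17 ← key C–C bond: conjugate addition of the laterally lithiated toluate 11 to enoate 14, then Dieckmann closure in the same pot (forms the second carbocycle, the future quinone ring).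
3. 11 ← benzylic bromide 7 + isoprenyl Grignard 10 (Cu-catalysed sp3–sp3 coupling); 7 ← 4,7-dimethylphthalide 5 ← 3,6-dimethylphthalic anhydride 4.
4. The benzene ring is formed first (Diels–Alder of 2,5-dimethylfuran with maleic anhydride, then dehydrative aromatisation); all ten carbons of 4 end up in the target.
5. Enoate 14 ← isobutyraldehyde by Horner–Wadsworth–Emmons olefination.

**Route**

Step 1
Reactants: 1 2,5-dimethylfuran; 2 maleic anhydride
Product: 3 exo-4,7-dimethyl-3a,4,7,7a-tetrahydro-4,7-epoxyisobenzofuran-1,3-dione (meso)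
Conditions: Et2O, rt, 24 h; filter the crystals
Reagents that add atoms: none
Why: Diels–Alder cycloaddition of the electron-rich furan with maleic anhydride is fast at rt and, being reversible, funnels to the crystalline exo adduct, whose four stereocentres form a meso set that is destroyed in step 2.

Step 2
Reactants: 3 exo-4,7-dimethyl-3a,4,7,7a-tetrahydro-4,7-epoxyisobenzofuran-1,3-dione
Product: 4 3,6-dimethylphthalic anhydride
Conditions: conc. H2SO4, −10 → 0 °C; pour onto ice, filter, dry
Reagents that add atoms: none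
Why: Acid-mediated opening of the oxa bridge and loss of water (dehydrative aromatisation) at low temperature outpaces retro-Diels–Alder and gives the symmetrical phthalic anhydride.

Step 3
Reactants: 4 3,6-dimethylphthalic anhydride
Product: 5 4,7-dimethylisobenzofuran-1(3H)-one (4,7-dimethylphthalide)
Conditions: NaBH4, THF, 0 °C → rt; then 6 M HCl, rt
Reagents that add atoms: none
Why: Borohydride reduction of a cyclic anhydride stops at the hydroxy acid, which lactonises on acidification, and the symmetry of 4 allows only one regioisomer.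

Step 4
Reactants: 5 4,7-dimethylisobenzofuran-1(3H)-one
Product: 7 methyl 2-(bromomethyl)-3,6-dimethylbenzoate, via acyl bromide 6 (not isolated)
Conditions: Ph3PBr2 (commercial, 1.1 equiv), neat, 170–180 °C; cool; MeOH, CH2Cl2, 0 °C → rt
Reagents that add atoms: dibromotriphenylphosphorane BrP(Br)(c1ccccc1)(c1ccccc1)c1ccccc1; methanol CO
Why: Lactone ring-opening by Ph3PBr2 (bromide SN2 at the benzylic C–O of the phosphonium-activated lactone) gives the ω-bromo acyl bromide, which methanol esterifies at once.

Step 5
Reactants: 8 3-methylbut-3-en-1-ol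
Product: 9 4-bromo-2-methylbut-1-ene
Conditions: PPh3, CBr4, CH2Cl2, 0 °C → rt; distil
Reagents that add atoms: carbon tetrabromide BrC(Br)(Br)Br
Why: Appel reaction converts the primary alcohol to the bromide by SN2 without touching the 1,1-disubstituted alkene.

Step 6
Reactants: 7 methyl 2-(bromomethyl)-3,6-dimethylbenzoate; 9 4-bromo-2-methylbut-1-ene
Product: 11 methyl 3,6-dimethyl-2-(4-methylpent-4-en-1-yl)benzoate, via Grignard reagent 10 (not isolated)
Conditions: 9, Mg, THF, rt → 40 °C; then 7, Li2CuCl4 (5 mol %), THF, −78 → 0 °C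
Reagents that add atoms: none
Why: Kochi-type copper-catalysed sp3–sp3 cross-coupling of a primary alkyl Grignard with a benzylic bromide is fast at low temperature, where the twisted, doubly ortho-substituted methyl ester is inert to the Grignard reagent.

Step 7
Reactants: 12 isobutyraldehyde; 13 trimethyl phosphonoacetate
Product: 14 methyl (E)-4-methylpent-2-enoate
Conditions: 13, NaH, THF, 0 °C; then 12, 0 °C → rt; distil
Reagents that add atoms: none
Why: Horner–Wadsworth–Emmons olefination of an α-branched aldehyde with a stabilised phosphonate anion gives the (E)-enoate with high selectivity.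

Step 8
Reactants: 11 methyl 3,6-dimethyl-2-(4-methylpent-4-en-1-yl)benzoate; 14 methyl (E)-4-methylpent-2-enoate
Product: 17 methyl 3-isopropyl-7-methyl-8-(4-methylpent-4-en-1-yl)-1-oxo-1,2,3,4-tetrahydronaphthalene-2-carboxylate (racemic), via benzylic lithium 15 (not isolated), via Michael adduct enolate 16 (not isolated)
Conditions: LDA (commercial solution, 1.1 equiv), THF, −78 °C, 30 min; 14 (1.2 equiv), −78 °C → rt; cold 1 M HCl
Reagents that add atoms: none
Why: Staunton–Weinreb annulation, in which LDA deprotonates the ortho-methyl group (primary and less hindered than the chain CH2), the soft benzylic anion undergoes intermolecular Michael addition to the enoate, and the resulting ester enolate closes onto the aryl ester by Dieckmann condensation, driven by the stable β-keto ester enolate; C2 and C3 are formed racemic and are removed later.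

Step 9
Reactants: 17 methyl 3-isopropyl-7-methyl-8-(4-methylpent-4-en-1-yl)-1-oxo-1,2,3,4-tetrahydronaphthalene-2-carboxylate
Product: 18 3-isopropyl-7-methyl-8-(4-methylpent-4-en-1-yl)-3,4-dihydronaphthalen-1(2H)-one (racemic)
Conditions: LiCl, DMSO, H2O (2 equiv), 150 °C
Reagents that add atoms: none
Why: Krapcho dealkoxycarbonylation of a β-keto ester (chloride SN2 at the O-methyl group, then decarboxylation) runs under neutral conditions that leave the acid-sensitive isopropenyl group and the ketone intact.

Step 10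
Reactants: 18 3-isopropyl-7-methyl-8-(4-methylpent-4-en-1-yl)-3,4-dihydronaphthalen-1(2H)-one
Product: 19 2-hydroxy-3-isopropyl-7-methyl-8-(4-methylpent-4-en-1-yl)naphthalene-1,4-dione (salvipisone)
Conditions: KOtBu (4 equiv), O2 (1 atm), t-BuOH, 30 °C; then cold 1 M HCl
Reagents that add atoms: dioxygen O=O
Why: Base-mediated autoxidation of a 1-tetralone oxygenates the enolate at C2 and then the benzylic C4, ending at the stable hydroxyquinone anion, so that the OH sits next to the original ketone (peri to the side chain) and the C3 stereocentre is erased.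

Step 11
Reactants: 19 2-hydroxy-3-isopropyl-7-methyl-8-(4-methylpent-4-en-1-yl)naphthalene-1,4-dione
Product: 20 acetylsalvipisone, 2-acetoxy-3-isopropyl-7-methyl-8-(4-methylpent-4-en-1-yl)naphthalene-1,4-dione
Conditions: Ac2O, pyridine, DMAP (cat.), CH2Cl2, 0 °C → rt
Reagents that add atoms: acetic anhydride CC(=O)OC(C)=O
Why: DMAP-catalysed O-acetylation of the acidic vinylogous-acid hydroxyl gives the 2-acetoxy-1,4-quinone, the more stable para-quinone of the two possible O-acyl tautomers.

**Compound list**
1 | 2,5-dimethylfuran | Cc1ccc(C)o1 | starting material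
2 | maleic anhydride | O=C1OC(=O)C=C1 | starting material
3 | (3aR,4S,7R,7aS)-4,7-dimethyl-3a,4,7,7a-tetrahydro-4,7-epoxyisobenzofuran-1,3-dione (exo adduct, meso) | C[C@]12C=C[C@](C)(O1)[C@@H]3C(=O)OC(=O)[C@H]23 | intermediate
4 | 3,6-dimethylphthalic anhydride | Cc1ccc(C)c2C(=O)OC(=O)c12 | intermediate
5 | 4,7-dimethylisobenzofuran-1(3H)-one | Cc1ccc(C)c2C(=O)OCc12 | intermediate
6 | 2-(bromomethyl)-3,6-dimethylbenzoyl bromide | Cc1ccc(C)c(C(Br)=O)c1CBr | intermediate
7 | methyl 2-(bromomethyl)-3,6-dimethylbenzoate | COC(=O)c1c(C)ccc(C)c1CBr | intermediate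
8 | 3-methylbut-3-en-1-ol | C=C(C)CCO | starting material
9 | 4-bromo-2-methylbut-1-ene | C=C(C)CCBr | intermediate
10 | (3-methylbut-3-en-1-yl)magnesium bromide | C=C(C)CC[Mg]Br | intermediate
11 | methyl 3,6-dimethyl-2-(4-methylpent-4-en-1-yl)benzoate | COC(=O)c1c(C)ccc(C)c1CCCC(C)=C | intermediate
12 | isobutyraldehyde | CC(C)C=O | starting material
13 | trimethyl phosphonoacetate | COC(=O)CP(=O)(OC)OC | starting material
14 | methyl (E)-4-methylpent-2-enoate | COC(=O)/C=C/C(C)C | intermediate
15 | methyl 6-(lithiomethyl)-3-methyl-2-(4-methylpent-4-en-1-yl)benzoate (benzylic lithium) | [Li]Cc1ccc(C)c(CCCC(C)=C)c1C(=O)OC | intermediate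
16 | lithium enolate of methyl 6-[2-(2-methoxy-2-oxoethyl)-3-methylbutyl]-3-methyl-2-(4-methylpent-4-en-1-yl)benzoate (racemic) | COC(O[Li])=CC(C(C)C)Cc1ccc(C)c(CCCC(C)=C)c1C(=O)OC | intermediate
17 | methyl 3-isopropyl-7-methyl-8-(4-methylpent-4-en-1-yl)-1-oxo-1,2,3,4-tetrahydronaphthalene-2-carboxylate (racemic, keto/enol and cis/trans mixture) | COC(=O)C1C(C(C)C)Cc2ccc(C)c(CCCC(C)=C)c2C1=O | intermediate
18 | 3-isopropyl-7-methyl-8-(4-methylpent-4-en-1-yl)-3,4-dihydronaphthalen-1(2H)-one (racemic) | CC(C)C1CC(=O)c2c(CCCC(C)=C)c(C)ccc2C1 | intermediate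
19 | 2-hydroxy-3-isopropyl-7-methyl-8-(4-methylpent-4-en-1-yl)naphthalene-1,4-dione (salvipisone) | C=C(C)CCCc1c(C)ccc2c1C(=O)C(O)=C(C(C)C)C2=O | intermediate
20 | acetylsalvipisone (achiral) | C=C(C)CCCc1c(C)ccc2c1C(=O)C(OC(C)=O)=C(C(C)C)C2=O | target

**Step count:** 11 steps in total. The longest linear sequence is 9 steps (1, 2, 3, 4, 6, 8, 9, 10, 11).

**Steps most likely to fail**

Step 8 (annulation). The β-isopropyl enoate is hindered and has a γ-hydrogen, so the basic toluate anion may deprotonate it or add sluggishly. The fallback sets out from 11 (with 12) and comes back at 17. Isobutyraldehyde 12 is condensed with dimethyl malonate (piperidine, AcOH, benzene, Dean–Stark) to dimethyl 2-(2-methylpropylidene)malonate F3, a far more electrophilic acceptor. The lithio-toluate from 11 (LDA, THF, −78 °C) is added to F3 at −78 °C and quenched cold to give dimethyl 2-{1-[2-(methoxycarbonyl)-4-methyl-3-(4-methylpent-4-en-1-yl)phenyl]-3-methylbutan-2-yl}malonate F4. Krapcho mono-dealkoxycarbonylation (NaCl, wet DMSO, 150 °C) gives methyl 6-[2-(2-methoxy-2-oxoethyl)-3-methylbutyl]-3-methyl-2-(4-methylpent-4-en-1-yl)benzoate F5, and a separate Dieckmann cyclisation (KOtBu, THF, 0 °C → rt) gives 17.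

Step 10 (autoxidation). Over-oxidation or ring cleavage could lower the yield. The fallback sets out from 18 and comes back at 19. One-pot Mukaiyama dehydrogenation (LDA, THF, −78 °C; then N-tert-butylbenzenesulfinimidoyl chloride) aromatises 18 to 3-isopropyl-7-methyl-8-(4-methylpent-4-en-1-yl)naphthalen-1-ol F6. Fremy's salt (aq. KH2PO4/acetone) oxidises the free para position to 2-isopropyl-6-methyl-5-(4-methylpent-4-en-1-yl)naphthalene-1,4-dione F7. Alkaline H2O2 (Na2CO3, aq. dioxane, 0 °C) gives 2,3-epoxy-2-isopropyl-6-methyl-5-(4-methylpent-4-en-1-yl)-2,3-dihydronaphthalene-1,4-dione F8. Warm aqueous NaOH/dioxane (hydroxide opening, then E1cB loss of the tertiary hydroxyl) and acidification give 19. This avoids the conc. H2SO4 usually used for the epoxide-to-hydroxyquinone change, which the isopropenyl group would not tolerate.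

Step 6 (Cu-catalysed coupling). Wurtz homocoupling of the benzylic bromide or Grignard attack on the ester could compete. The fallback sets out from 7 (with 9) and comes back at 11. The bromide of 7 is displaced with sodium benzenesulfinate (DMF, rt) to give methyl 3,6-dimethyl-2-[(phenylsulfonyl)methyl]benzoate F1. Its sulfonyl-stabilised benzylic anion (NaH, DMF, 0 °C) is alkylated with 9 to give methyl 3,6-dimethyl-2-[4-methyl-1-(phenylsulfonyl)pent-4-en-1-yl]benzoate F2. Reductive desulfonylation (Mg, MeOH, cat. HgCl2, rt) then delivers 11.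

**Further compounds**
F1 | step 6 | methyl 3,6-dimethyl-2-[(phenylsulfonyl)methyl]benzoate | COC(=O)c1c(C)ccc(C)c1CS(=O)(=O)c1ccccc1
F2 | step 6 | methyl 3,6-dimethyl-2-[4-methyl-1-(phenylsulfonyl)pent-4-en-1-yl]benzoate (racemic) | COC(=O)c1c(C)ccc(C)c1C(CCC(C)=C)S(=O)(=O)c1ccccc1
F3 | step 8 | dimethyl 2-(2-methylpropylidene)malonate | COC(=O)C(=CC(C)C)C(=O)OC
F4 | step 8 | dimethyl 2-{1-[2-(methoxycarbonyl)-4-methyl-3-(4-methylpent-4-en-1-yl)phenyl]-3-methylbutan-2-yl}malonate (racemic) | COC(=O)C(C(=O)OC)C(C(C)C)Cc1ccc(C)c(CCCC(C)=C)c1C(=O)OC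
F5 | step 8 | methyl 6-[2-(2-methoxy-2-oxoethyl)-3-methylbutyl]-3-methyl-2-(4-methylpent-4-en-1-yl)benzoate (racemic) | COC(=O)CC(C(C)C)Cc1ccc(C)c(CCCC(C)=C)c1C(=O)OC
F6 | step 10 | 3-isopropyl-7-methyl-8-(4-methylpent-4-en-1-yl)naphthalen-1-ol | CC(C)c1cc(O)c2c(CCCC(C)=C)c(C)ccc2c1
F7 | step 10 | 2-isopropyl-6-methyl-5-(4-methylpent-4-en-1-yl)naphthalene-1,4-dione | C=C(C)CCCc1c(C)ccc2c1C(=O)C=C(C(C)C)C2=O
F8 | step 10 | 2,3-epoxy-2-isopropyl-6-methyl-5-(4-methylpent-4-en-1-yl)-2,3-dihydronaphthalene-1,4-dione (racemic cis-epoxide) | C=C(C)CCCc1c(C)ccc2c1C(=O)C1OC1(C(C)C)C2=O
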